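**Retrosynthetic overview**

1. The last C–C bond is C6–C7: a copper-mediated Stille-type coupling joins a (5Z)-iodomethylene bromocyclopentenone to an (E)-vinylstannane carrying C1–C6 and the C4 stereocentre (Noyori transfer hydrogenation); desilylation ends the route.
2. Key disconnection: the ring C8–C12 comes from a 1-ethynylcyclobut-2-en-1-ol (ring C9–C10–C11–C12) by a gold-catalysed, NIS-terminated 1,2-shift of C12 from C9 to the alkyne carbon C8. This one operation forms the five-membered ring, the C8–C12 bond at the fully substituted carbon, the C9 ketone, the 7Z geometry and the C7–I handle.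
3. Enabling feature: in the strained four-membered ring, C9 carries both a hydroxyl group and the ethynyl group (C8, C7) and is flanked by C12, a fully substituted sp3 carbon bearing the silyloxy oxygen. The oxygen on C9 pushes, C12 migrates with retention, and strain release drives the shift.
4. C12 is set on the cyclobutane by palladium-catalysed decarboxylative asymmetric allylation of the enediol carbonate from 1,2-bis(trimethylsiloxy)cyclobutene. The allyl group becomes C13–C20 (ozonolysis, Z-selective Wittig); C10–Br and C10=C11 come from enolate bromination, selenation and selenoxide elimination.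
5. Order of rings: cyclobutanone (purchased ring) → 2-bromocyclobutenone → cyclopentenone (key step); no other ring is formed.

Key step: step 15

Remark: prostanoid numbering is used for the atoms (C1 = ester carbon, ring = C8–C12, side chain = C13–C20), and the SMILES is read as (4S,5E,7Z,12R,14Z,17Z).

**Route**

Step 1
Reactants: 1 (3Z)-hex-3-en-1-ol
Product: 2 (3Z)-1-iodohex-3-ene
Conditions: I2, PPh3, imidazole, CH2Cl2, 0 °C to rt
Reagents that add atoms: iodine, II
Why: Appel-type iodination of a primary alcohol by SN2 displacement of the oxyphosphonium ion, which leaves the Z-alkene untouched.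

Step 2
Reactants: 2 (3Z)-1-iodohex-3-ene
Product: 3 [(3Z)-hex-3-en-1-yl]triphenylphosphonium iodide
Conditions: PPh3, MeCN, reflux
Reagents that add atoms: triphenylphosphine, c1ccc(cc1)P(c1ccccc1)c1ccccc1
Why: SN2 quaternisation of triphenylphosphine by a primary iodide gives the Wittig salt.

Step 3
Reactants: 4 methyl 4-chloro-4-oxobutanoate + 5 ethynyltrimethylsilane
Product: 6 methyl 4-oxo-6-(trimethylsilyl)hex-5-ynoate
Conditions: PdCl2(PPh3)2 (2 mol %), CuI (4 mol %), Et3N (1.2 equiv), THF, rt
Reagents that add atoms: none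
Why: acyl Sonogashira coupling of an acid chloride with a terminal alkyne should give the ynone, the ester and the C–Si bond being inert.

Step 4
Reactants: 6 methyl 4-oxo-6-(trimethylsilyl)hex-5-ynoate
Product: 7 methyl (4S)-4-hydroxy-6-(trimethylsilyl)hex-5-ynoate
Conditions: Ru[(S,S)-TsDPEN](p-cymene) (1 mol %), iPrOH, 25 °C; used directly in step 5
Reagents that add atoms: none
Why: Noyori asymmetric transfer hydrogenation of an alkynyl ketone, in which the alkyne plays the role of the π-substituent so that the (S,S)-catalyst should deliver hydride to give the 4S alcohol; neutral conditions and immediate silylation avoid lactonisation.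

Step 5
Reactants: 7 methyl (4S)-4-hydroxy-6-(trimethylsilyl)hex-5-ynoate
Product: 8 methyl (4S)-4-(tert-butyldimethylsiloxy)-6-(trimethylsilyl)hex-5-ynoate
Conditions: TBSCl, imidazole, DMF, 0 °C to rt
Reagents that add atoms: tert-butyldimethylsilyl chloride, CC(C)(C)[Si](C)(C)Cl
Why: standard silylation of a secondary alcohol blocks lactonisation and protects O4 until the last step.

Step 6
Reactants: 8 methyl (4S)-4-(tert-butyldimethylsiloxy)-6-(trimethylsilyl)hex-5-ynoate
Product: 9 methyl (4S)-4-(tert-butyldimethylsiloxy)hex-5-ynoate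
Conditions: K2CO3 (0.2 equiv), MeOH, 0 °C
Reagents that add atoms: none
Why: methoxide cleaves the alkynyl C–Si bond selectively, while the silyl ether and the methyl ester (in methanol) are unchanged.

Step 7
Reactants: 9 methyl (4S)-4-(tert-butyldimethylsiloxy)hex-5-ynoate
Product: 10 methyl (4S,5E)-4-(tert-butyldimethylsiloxy)-6-(tributylstannyl)hex-5-enoate
Conditions: Bu3SnH, PdCl2(PPh3)2 (2 mol %), THF, 0 °C
Reagents that add atoms: tributyltin hydride, CCCC[SnH](CCCC)CCCC
Why: palladium-catalysed hydrostannylation adds Sn–H syn across the terminal alkyne, and the bulky silyloxy group should direct tin to the terminal carbon to give the E-stannane.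

Step 8
Reactants: 11 1,2-bis(trimethylsiloxy)cyclobut-1-ene + 12 allyl chloroformate
Product: 14 prop-2-en-1-yl 2-(trimethylsiloxy)cyclobut-1-en-1-yl carbonate, via lithium enolate 13 (not isolated)
Conditions: MeLi (1.0 equiv), THF, 0 °C; then allyl chloroformate, −78 to 0 °C
Reagents that add atoms: none
Why: MeLi cleaves one O–Si bond to give the regiodefined lithium enolate, which is O-acylated by the chloroformate to the enol carbonate needed for decarboxylative allylation.

Step 9
Reactants: 14 prop-2-en-1-yl 2-(trimethylsiloxy)cyclobut-1-en-1-yl carbonate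
Product: 15 (2S)-2-(prop-2-en-1-yl)-2-(trimethylsiloxy)cyclobutan-1-one
Conditions: Pd2(dba)3 (2.5 mol %), (R)-t-Bu-PHOX (6 mol %; the antipode if a first run shows the opposite sense), toluene, 25 °C
Reagents that add atoms: none
Why: Tsuji–Trost decarboxylative asymmetric allylic alkylation, in which zerovalent palladium ionises the allyl carbonate, CO2 is lost and the chiral palladium enolate–allyl pair recombines at the siloxy-bearing enolate carbon, so that the ligand sets the fully substituted stereocentre C12.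

Step 10
Reactants: 15 (2S)-2-(prop-2-en-1-yl)-2-(trimethylsiloxy)cyclobutan-1-one
Product: 17 2-[(1S)-2-oxo-1-(trimethylsiloxy)cyclobutyl]acetaldehyde, via ozonide 16 (not isolated)
Conditions: O3, CH2Cl2, −78 °C; then PPh3, −78 °C to rt
Reagents that add atoms: ozone, [O-][O+]=O
Why: ozonolysis with reductive work-up cleaves the terminal alkene to the C14 aldehyde under anhydrous conditions that spare the silyl ether and the ketone.

Step 11
Reactants: 17 2-[(1S)-2-oxo-1-(trimethylsiloxy)cyclobutyl]acetaldehyde + 3 [(3Z)-hex-3-en-1-yl]triphenylphosphonium iodide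
Product: 19 (2S)-2-[(2Z,5Z)-octa-2,5-dien-1-yl]-2-(trimethylsiloxy)cyclobutan-1-one, via phosphorus ylide 18 (not isolated)
Conditions: 3, NaN(SiMe3)2, THF, −78 to 0 °C; then 17 (1.0 equiv ylide), −78 °C to rt
Reagents that add atoms: none
Why: Wittig reaction of a non-stabilised ylide under lithium-free conditions should give the Z-alkene (C14=C15), the aldehyde reacting in preference to the hindered ketone, and this happens before any enone exists in the molecule.

Step 12
Reactants: 19 (2S)-2-[(2Z,5Z)-octa-2,5-dien-1-yl]-2-(trimethylsiloxy)cyclobutan-1-one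
Product: 21 (2R)-4-bromo-2-[(2Z,5Z)-octa-2,5-dien-1-yl]-4-(phenylselanyl)-2-(trimethylsiloxy)cyclobutan-1-one (C4 epimers; C2 arranged as in 19), via bromo ketone 20 (not isolated)
Conditions: LiN(SiMe3)2 (1.05 equiv), THF, −78 °C, then NBS (1.0 equiv); then LiN(SiMe3)2 (1.1 equiv), −78 °C, then PhSeCl (1.05 equiv)
Reagents that add atoms: N-bromosuccinimide, BrN1C(=O)CCC1=O; phenylselenyl chloride, Cl[Se]c1ccccc1
Why: C10 is the only enolisable position, so two successive enolate trappings (bromination, then selenation of the more acidic bromo ketone) put bromine and selenium on C10 without touching the isolated alkenes.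

Step 13
Reactants: 21 (2R)-4-bromo-2-[(2Z,5Z)-octa-2,5-dien-1-yl]-4-(phenylselanyl)-2-(trimethylsiloxy)cyclobutan-1-one
Product: 23 (4R)-2-bromo-4-[(2Z,5Z)-octa-2,5-dien-1-yl]-4-(trimethylsiloxy)cyclobut-2-en-1-one, via selenoxide 22 (not isolated)
Conditions: mCPBA (1.0 equiv), CH2Cl2, −78 °C; then iPr2NH, −78 to 0 °C; product kept cold and used promptly
Reagents that add atoms: none
Why: selenoxide syn-elimination, for which the only β-hydrogens are on C11, should give the 2-bromocyclobutenone; oxidation at selenium at −78 °C is faster than Baeyer–Villiger or alkene oxidation.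

Step 14
Reactants: 23 (4R)-2-bromo-4-[(2Z,5Z)-octa-2,5-dien-1-yl]-4-(trimethylsiloxy)cyclobut-2-en-1-one + 24 ethynylmagnesium bromide
Product: 25 (4R)-2-bromo-1-ethynyl-4-[(2Z,5Z)-octa-2,5-dien-1-yl]-4-(trimethylsiloxy)cyclobut-2-en-1-ol (both C1 epimers)
Conditions: HC≡CMgBr (1.5 equiv), THF, −78 °C; saturated NH4Cl added at −78 °C
Reagents that add atoms: none
Why: 1,2-addition of an alkynyl Grignard reagent to the cyclobutenone carbonyl; both C9 epimers are usable because C9 becomes the ketone in step 15, and the cold quench avoids silyl transfer or ring opening of the alkoxide.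

Step 15
Reactants: 25 (4R)-2-bromo-1-ethynyl-4-[(2Z,5Z)-octa-2,5-dien-1-yl]-4-(trimethylsiloxy)cyclobut-2-en-1-ol
Product: 26 (4R,5Z)-2-bromo-5-(iodomethylidene)-4-[(2Z,5Z)-octa-2,5-dien-1-yl]-4-(trimethylsiloxy)cyclopent-2-en-1-one
Conditions: NIS (1.3 equiv), Ph3PAuNTf2 (2 mol %), 2,6-di-tert-butylpyridine (1.2 equiv), CH2Cl2, −30 to 0 °C, dark
Reagents that add atoms: N-iodosuccinimide, IN1C(=O)CCC1=O
Why: Proposed new method: cationic monovalent gold binds the ethynyl group of 25 and the antiperiplanar C9–C12 ring bond shifts to the inner alkyne carbon C8 while the C9 hydroxyl becomes the C9 ketone (semipinacol 1,2-shift driven by release of cyclobutene strain), giving a vinyl-gold species that NIS should intercept by iododeauration faster than the buffered proton can; the closest known reactions are the gold-catalysed ring expansion of 1-alkynylcyclobutanols to 2-alkylidenecyclopentanones and the NIS capture of vinyl-gold intermediates in other gold-catalysed alkyne additions, neither of which has been run on a 1-ethynylcyclobut-2-enol. The five-membered ring C8–C9–C10–C11–C12 arises by one-carbon ring expansion of the four-membered ring C9–C10–C11–C12, the alkyne carbon C8 being inserted between C9 and C12 by a suprafacial 1,2-alkyl shift and not by a cyclisation. No new stereocentre is formed: C12 migrates with retention so its configuration from step 9 is carried over, the C9 carbinol centre (both epimers) is erased, and the geometry of the new C7=C8 bond follows from anti addition of C12 and gold across the alkyne, which places iodine cis to the C9 carbonyl (5Z). The step needs C12 and not the vinylic C10 to migrate, which the substrate should secure because C12 is sp3, fully substituted and carries a siloxy oxygen that stabilises the shifting centre, whereas C10 is an sp2 carbon deactivated by bromine and its shift would give an unconjugated ketone; it also needs the alkyne to react before the two Z-alkenes of the side chain, which the alkynophilic catalyst and the absence of free acid (hindered pyridine) should ensure.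

Step 16
Reactants: 26 (4R,5Z)-2-bromo-5-(iodomethylidene)-4-[(2Z,5Z)-octa-2,5-dien-1-yl]-4-(trimethylsiloxy)cyclopent-2-en-1-one + 10 methyl (4S,5E)-4-(tert-butyldimethylsiloxy)-6-(tributylstannyl)hex-5-enoate
Product: 27 methyl (4S,5E,7Z,12R,14Z,17Z)-10-bromo-4-(tert-butyldimethylsiloxy)-9-oxo-12-(trimethylsiloxy)prosta-5,7,10,14,17-pentaen-1-oate
Conditions: Cu(O2CC4H3S) (copper thiophene-2-carboxylate, 1.5 equiv), NMP, 0 °C to rt, dark
Reagents that add atoms: none
Why: Allred–Liebeskind coupling, in which monovalent copper transmetalates the vinylstannane and couples it with the β-iodoenone (assisted by the carbonyl cis to iodine) with retention at both alkenes, while the vinylic C–Br bond, which a palladium catalyst could attack, should stay intact.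

Step 17
Reactants: 27 methyl (4S,5E,7Z,12R,14Z,17Z)-10-bromo-4-(tert-butyldimethylsiloxy)-9-oxo-12-(trimethylsiloxy)prosta-5,7,10,14,17-pentaen-1-oate
Product: 28 methyl (4S,5E,7Z,12R,14Z,17Z)-10-bromo-4,12-dihydroxy-9-oxoprosta-5,7,10,14,17-pentaen-1-oate (target)
Conditions: HF·pyridine, pyridine, THF, 0 °C to rt
Reagents that add atoms: none
Why: buffered fluoride cleaves both silyl ethers (the tertiary trimethylsilyl ether first) under conditions mild enough for the trienone, the vinyl bromide and the ester.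

**Compound list**

1 | (3Z)-hex-3-en-1-ol | CC/C=C\CCO | starting material
2 | (3Z)-1-iodohex-3-ene | CC/C=C\CCI | intermediate
3 | [(3Z)-hex-3-en-1-yl]triphenylphosphonium iodide | CC/C=C\CC[P+](c1ccccc1)(c1ccccc1)c1ccccc1.[I-] | intermediate
4 | methyl 4-chloro-4-oxobutanoate | COC(=O)CCC(=O)Cl | starting material
5 | ethynyltrimethylsilane | C#C[Si](C)(C)C | starting material
6 | methyl 4-oxo-6-(trimethylsilyl)hex-5-ynoate | COC(=O)CCC(=O)C#C[Si](C)(C)C | intermediate
7 | methyl (4S)-4-hydroxy-6-(trimethylsilyl)hex-5-ynoate | C[Si](C)(C)C#C[C@@H](O)CCC(=O)OC | intermediate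
8 | methyl (4S)-4-(tert-butyldimethylsiloxy)-6-(trimethylsilyl)hex-5-ynoate | C[Si](C)(C)C#C[C@@H](O[Si](C)(C)C(C)(C)C)CCC(=O)OC | intermediate
9 | methyl (4S)-4-(tert-butyldimethylsiloxy)hex-5-ynoate | C#C[C@@H](O[Si](C)(C)C(C)(C)C)CCC(=O)OC | intermediate
10 | methyl (4S,5E)-4-(tert-butyldimethylsiloxy)-6-(tributylstannyl)hex-5-enoate | CCCC[Sn](CCCC)(CCCC)/C=C/[C@@H](O[Si](C)(C)C(C)(C)C)CCC(=O)OC | intermediate
11 | 1,2-bis(trimethylsiloxy)cyclobut-1-ene | C[Si](C)(C)OC1=C(O[Si](C)(C)C)CC1 | starting material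
12 | allyl chloroformate (prop-2-en-1-yl carbonochloridate) | C=CCOC(=O)Cl | starting material
13 | lithium 2-(trimethylsiloxy)cyclobut-1-en-1-olate | [Li]OC1=C(O[Si](C)(C)C)CC1 | intermediate
14 | prop-2-en-1-yl 2-(trimethylsiloxy)cyclobut-1-en-1-yl carbonate | C=CCOC(=O)OC1=C(O[Si](C)(C)C)CC1 | intermediate
15 | (2S)-2-(prop-2-en-1-yl)-2-(trimethylsiloxy)cyclobutan-1-one | C=CC[C@@]1(O[Si](C)(C)C)CCC1=O | intermediate
16 | 3-{[(1S)-2-oxo-1-(trimethylsiloxy)cyclobutyl]methyl}-1,2,4-trioxolane (ozonide) | C1OC(C[C@@]2(O[Si](C)(C)C)CCC2=O)OO1 | intermediate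
17 | 2-[(1S)-2-oxo-1-(trimethylsiloxy)cyclobutyl]acetaldehyde | O=CC[C@@]1(O[Si](C)(C)C)CCC1=O | intermediate
18 | [(3Z)-hex-3-en-1-ylidene]triphenylphosphorane | CC/C=C\CC=P(c1ccccc1)(c1ccccc1)c1ccccc1 | intermediate
19 | (2S)-2-[(2Z,5Z)-octa-2,5-dien-1-yl]-2-(trimethylsiloxy)cyclobutan-1-one | CC/C=C\C/C=C\C[C@@]1(O[Si](C)(C)C)CCC1=O | intermediate
20 | (2R)-4-bromo-2-[(2Z,5Z)-octa-2,5-dien-1-yl]-2-(trimethylsiloxy)cyclobutan-1-one (C4 epimers; C2 arranged as in 19, the descriptor changes by priority only) | CC/C=C\C/C=C\C[C@@]1(O[Si](C)(C)C)CC(Br)C1=O | intermediate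
21 | (2R)-4-bromo-2-[(2Z,5Z)-octa-2,5-dien-1-yl]-4-(phenylselanyl)-2-(trimethylsiloxy)cyclobutan-1-one (C4 epimers) | CC/C=C\C/C=C\C[C@@]1(O[Si](C)(C)C)CC(Br)([Se]c2ccccc2)C1=O | intermediate
22 | (2R)-4-bromo-2-[(2Z,5Z)-octa-2,5-dien-1-yl]-4-(phenylseleninyl)-2-(trimethylsiloxy)cyclobutan-1-one (selenoxide) | CC/C=C\C/C=C\C[C@@]1(O[Si](C)(C)C)CC(Br)([Se](=O)c2ccccc2)C1=O | intermediate
23 | (4R)-2-bromo-4-[(2Z,5Z)-octa-2,5-dien-1-yl]-4-(trimethylsiloxy)cyclobut-2-en-1-one | CC/C=C\C/C=C\C[C@@]1(O[Si](C)(C)C)C=C(Br)C1=O | intermediate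
24 | ethynylmagnesium bromide | C#C[Mg]Br | starting material
25 | (4R)-2-bromo-1-ethynyl-4-[(2Z,5Z)-octa-2,5-dien-1-yl]-4-(trimethylsiloxy)cyclobut-2-en-1-ol (both C1 epimers) | CC/C=C\C/C=C\C[C@@]1(O[Si](C)(C)C)C=C(Br)C1(O)C#C | intermediate
26 | (4R,5Z)-2-bromo-5-(iodomethylidene)-4-[(2Z,5Z)-octa-2,5-dien-1-yl]-4-(trimethylsiloxy)cyclopent-2-en-1-one | CC/C=C\C/C=C\C[C@@]1(O[Si](C)(C)C)C=C(Br)C(=O)/C1=C\I | intermediate
27 | methyl (4S,5E,7Z,12R,14Z,17Z)-10-bromo-4-(tert-butyldimethylsiloxy)-9-oxo-12-(trimethylsiloxy)prosta-5,7,10,14,17-pentaen-1-oate | CC/C=C\C/C=C\C[C@@]1(O[Si](C)(C)C)C=C(Br)C(=O)/C1=C\C=C\[C@@H](O[Si](C)(C)C(C)(C)C)CCC(=O)OC | intermediate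
28 | methyl (4S,5E,7Z,12R,14Z,17Z)-10-bromo-4,12-dihydroxy-9-oxoprosta-5,7,10,14,17-pentaen-1-oate | CC/C=C\C/C=C\C[C@@]1(O)C=C(Br)C(=O)/C1=C\C=C\[C@@H](O)CCC(=O)OC | target

**Totals and risks**

Total step count: 17. Longest linear sequence: 10 steps (steps 8 to 17, from 11 to 28).

Steps most likely to fail:

Step 15 (the labelled step). The vinyl-gold intermediate may be protonated before it is iodinated, the terminal alkyne may be iodinated at carbon first (which would lead to the wrong alkene geometry), the side-chain alkenes may be iodinated, or C10 may migrate in place of C12. The fallback uses established reactions only, sets out from 19 and 10 and comes back at 27. Ethynylmagnesium bromide adds to 19 to give (2S)-1-ethynyl-2-[(2Z,5Z)-octa-2,5-dien-1-yl]-2-(trimethylsiloxy)cyclobutan-1-ol F1. Iododestannylation of 10 (I2, CH2Cl2, 0 °C) gives methyl (4S,5E)-4-(tert-butyldimethylsiloxy)-6-iodohex-5-enoate F2. Sonogashira coupling of F1 with F2 (PdCl2(PPh3)2, CuI, Et3N) gives the enynyl cyclobutanol F3. The known gold-catalysed ring expansion of a saturated 1-alkynylcyclobutanol (Ph3PAuNTf2, CH2Cl2, protodeauration, the more substituted carbon C12 migrating) should then give the (7E)-dienone F4. Enolate bromination and selenation as in step 12 give the bromo selenide F5, and selenoxide elimination as in step 13 gives the (7E)-isomer of 27, F6. Irradiation (350 nm, benzene) equilibrates the C7=C8 geometry; 27 is separated and F6 is recycled.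

Step 9. Facial discrimination in the allylation of the small, oxygen-substituted enolate may be poor, or O-allylation may compete. The fallback sets out from 11 and comes back at 15, and replaces the enolate alkylation by an enantioselective carbonyl addition. Bromine (pentane, −60 °C) converts 11 into cyclobutane-1,2-dione F7. Catalytic asymmetric allylation of one carbonyl group (Ti(OiPr)4, (S)- or (R)-BINOL, iPrOH, tetraallylstannane, CH2Cl2) should give (2S)-2-hydroxy-2-(prop-2-en-1-yl)cyclobutan-1-one F8, which is silylated at once (TMSCl, imidazole) to 15 before any ketol rearrangement can set in.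

Step 13. Baeyer–Villiger-type oxidation or electrocyclic opening of the strained ketone may compete with the syn-elimination. The fallback sets out from 19 and comes back at 27, and moves the introduction of the C10=C11 bond to the five-membered ring. Two cycles of LiN(SiMe3)2/NBS give (2R)-4,4-dibromo-2-[(2Z,5Z)-octa-2,5-dien-1-yl]-2-(trimethylsiloxy)cyclobutan-1-one F9. Ethynylmagnesium bromide with CeCl3 at −78 °C gives the dibromo ethynyl carbinol F10. The conditions of step 15 (a CBr2 carbon cannot compete with C12 in the shift) should give the 2,2-dibromo-5-(iodomethylidene)cyclopentanone F11. The coupling of step 16 with 10 gives the 10,10-dibromide F12, and E2 dehydrobromination (DBU, CH2Cl2, 0 °C) then gives 27.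

**Further compounds**

F1 | step 15 | (2S)-1-ethynyl-2-[(2Z,5Z)-octa-2,5-dien-1-yl]-2-(trimethylsiloxy)cyclobutan-1-ol (C1 epimers) | CC/C=C\C/C=C\C[C@@]1(O[Si](C)(C)C)CCC1(O)C#C
F2 | step 15 | methyl (4S,5E)-4-(tert-butyldimethylsiloxy)-6-iodohex-5-enoate | I/C=C/[C@@H](O[Si](C)(C)C(C)(C)C)CCC(=O)OC
F3 | step 15 | methyl (4S,5E)-4-(tert-butyldimethylsiloxy)-8-{(2S)-1-hydroxy-2-[(2Z,5Z)-octa-2,5-dien-1-yl]-2-(trimethylsiloxy)cyclobutyl}oct-5-en-7-ynoate | CC/C=C\C/C=C\C[C@@]1(O[Si](C)(C)C)CCC1(O)C#C/C=C/[C@@H](O[Si](C)(C)C(C)(C)C)CCC(=O)OC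
F4 | step 15 | methyl (4S,5E,7E,12S,14Z,17Z)-4-(tert-butyldimethylsiloxy)-9-oxo-12-(trimethylsiloxy)prosta-5,7,14,17-tetraen-1-oate (C12 arranged as in 27) | CC/C=C\C/C=C\C[C@@]1(O[Si](C)(C)C)CCC(=O)/C1=C/C=C/[C@@H](O[Si](C)(C)C(C)(C)C)CCC(=O)OC
F5 | step 15 | methyl (4S,5E,7E,12R,14Z,17Z)-10-bromo-4-(tert-butyldimethylsiloxy)-9-oxo-10-(phenylselanyl)-12-(trimethylsiloxy)prosta-5,7,14,17-tetraen-1-oate (C10 epimers) | CC/C=C\C/C=C\C[C@@]1(O[Si](C)(C)C)CC(Br)([Se]c2ccccc2)C(=O)/C1=C/C=C/[C@@H](O[Si](C)(C)C(C)(C)C)CCC(=O)OC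
F6 | step 15 | methyl (4S,5E,7E,12R,14Z,17Z)-10-bromo-4-(tert-butyldimethylsiloxy)-9-oxo-12-(trimethylsiloxy)prosta-5,7,10,14,17-pentaen-1-oate | CC/C=C\C/C=C\C[C@@]1(O[Si](C)(C)C)C=C(Br)C(=O)/C1=C/C=C/[C@@H](O[Si](C)(C)C(C)(C)C)CCC(=O)OC
F7 | step 9 | cyclobutane-1,2-dione | O=C1CCC1=O
F8 | step 9 | (2S)-2-hydroxy-2-(prop-2-en-1-yl)cyclobutan-1-one | C=CC[C@@]1(O)CCC1=O
F9 | step 13 | (2R)-4,4-dibromo-2-[(2Z,5Z)-octa-2,5-dien-1-yl]-2-(trimethylsiloxy)cyclobutan-1-one | CC/C=C\C/C=C\C[C@@]1(O[Si](C)(C)C)CC(Br)(Br)C1=O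
F10 | step 13 | (4R)-2,2-dibromo-1-ethynyl-4-[(2Z,5Z)-octa-2,5-dien-1-yl]-4-(trimethylsiloxy)cyclobutan-1-ol (C1 epimers) | CC/C=C\C/C=C\C[C@@]1(O[Si](C)(C)C)CC(Br)(Br)C1(O)C#C
F11 | step 13 | (4R,5Z)-2,2-dibromo-5-(iodomethylidene)-4-[(2Z,5Z)-octa-2,5-dien-1-yl]-4-(trimethylsiloxy)cyclopentan-1-one | CC/C=C\C/C=C\C[C@@]1(O[Si](C)(C)C)CC(Br)(Br)C(=O)/C1=C\I
F12 | step 13 | methyl (4S,5E,7Z,12R,14Z,17Z)-10,10-dibromo-4-(tert-butyldimethylsiloxy)-9-oxo-12-(trimethylsiloxy)prosta-5,7,14,17-tetraen-1-oate | CC/C=C\C/C=C\C[C@@]1(O[Si](C)(C)C)CC(Br)(Br)C(=O)/C1=C\C=C\[C@@H](O[Si](C)(C)C(C)(C)C)CCC(=O)OC
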